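A small charge of free catalyst, 3.7 mM against 0.10 M of substrate, has to go round 27.0 times to use up the substrate, and a capture agent stands ready to take it out of the round.

    substrate + free catalyst → catalyst intermediate A (k1 = 79 L mol⁻¹ h⁻¹)
    reagent + catalyst intermediate A → catalyst intermediate B (k2 = 57 L mol⁻¹ h⁻¹)
    catalyst intermediate B → free catalyst + product (k3 = 13 h⁻¹)
    2 reagent → homo dimer (k4 = 5.0 L mol⁻¹ h⁻¹)
    catalyst intermediate A + capture agent → trapped intermediate (k5 = 14 L mol⁻¹ h⁻¹)

substrate 0.10 M; reagent 0.150 M; capture agent 0.100 M; free catalyst 3.7 mM

1. the form that holds most of the catalyst when 10% of the substrate are converted (trapped intermediate / free catalyst / catalyst intermediate B / catalyst intermediate A)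
2. its share of the catalyst then
3. apparent order in reagent when 10% of the substrate are converted (percent change of the rate of making product for one percent more reagent charged)

Catalyst intermediate A stands at a fork: the reagent carries it on, the capture agent traps it. Both rates contain [catalyst intermediate A], so their quotient is free of it, but it still moves with [reagent] and [capture agent]. This is the capture odds, the capture constant times [capture agent] over the reagent constant times [reagent], a selectivity factor for the fork. As charged it is 0.164, so the fork favours the round by 6.10 to one. Trapping looks like a side matter, and still it comes out ahead in the reckoning below.

The odds hold per passage, though, and passages repeat. Reagent also dimerises, with a first half-life of 0.667 h by that step alone, shorter than the 1.27 h at which 10% of the substrate is converted. Taking dimerisation as reagent's sole loss, [reagent] is down by a factor 2.91 by then. Catalyst intermediate A then moves on at 2.94 h⁻¹, and the odds have grown to 0.476.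

A working catalyst divides its time among its forms by their time constants; the two forms other than catalyst intermediate A take 0.204 h per round at charged substrate. Capture removes, per hour, its rate times the share in catalyst intermediate A. Summed up to that moment, the loss exponent is 0.923. This reckoning therefore gives trapped intermediate with a share of 60.2%. It stops short of the order.

The forecast also names trapped intermediate, but at 36%, “narrowly ahead of intermediate A”, a lower share than reckoned here, and it gives an order of 0.65.

The simulation gives trapped intermediate at 55.9%, with catalyst intermediate A at 25.4%, and an order of 1.3. With the simulated [reagent] and [capture agent], the odds read 0.266 after 0.400 h and 1.18 after 4.00 h. After 40.0 h the trapped form holds 100% of the catalyst and product stands at 9.28% of the substrate charged, an average of 0.399 trapped per product, while 87.0% of the substrate remains.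

(The rate constants were set for the occasion.)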